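**Target:** (4R)-4-(2,5-dibromo-1H-indol-3-yl)-4,5-dihydro-1H-imidazol-2-amine. The stereocentre in the given SMILES is R (priorities N3 > C5H2 > indol-3-yl > H).

**Retrosynthetic overview**
1. Target 16 ⇐ protected cyclic guanidine 13 by removal of the N-sulfonyl (Tces) group on the guanidine and the N-tosyl group on the indole.
2. 13 ⇐ open-chain Tces-guanidine 11 by a catalytic enantioselective intramolecular nitrene insertion into the indol-3-ylmethylene C–H bond (proposed new step). This closes the imidazoline ring, the only ring built, and sets C4.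
3. 11 ⇐ amine 6 + S-methylisothiourea 10 (from sulfamate 7, CS2, MeI, NH3).
4. 6 ⇐ 5-bromotryptamine 1 (indole bought intact) by N-phthaloylation, C2 bromination, N-tosylation and hydrazinolysis.

Assumption: 1 is used as the free base, and the (S)-tert-leucinate catalyst in step 8 is taken to give the (4R) product; if the first run (X-ray of 13, anomalous dispersion) shows the opposite sense, the mirror-image catalyst from (R)-tert-leucine is used unchanged otherwise.

**Route**

Step 1
Reactants: 1 5-bromotryptamine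
Product: 3 2-[2-(5-bromo-1H-indol-3-yl)ethyl]isoindoline-1,3-dione, via phthalamic acid 2 (not isolated)
Conditions: phthalic anhydride (1.05 equiv), Et3N (0.1 equiv), toluene, reflux, Dean–Stark
Reagents that add atoms: phthalic anhydride (O=C1OC(=O)c2ccccc12)
Why: Gabriel-type imide formation (acylation to the amic acid, then cyclodehydration) masks the amine as a group without N–H, so later bromination and tosylation touch only the indole.

Step 2
Reactants: 3 2-[2-(5-bromo-1H-indol-3-yl)ethyl]isoindoline-1,3-dione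
Product: 4 2-[2-(2,5-dibromo-1H-indol-3-yl)ethyl]isoindoline-1,3-dione
Conditions: NBS (1.02 equiv), SiO2, CH2Cl2, rt, dark
Reagents that add atoms: N-bromosuccinimide (O=C1CCC(=O)N1Br)
Why: Electrophilic aromatic bromination of a 3-substituted indole ends at C2, the only free pyrrole carbon; the benzo ring is deactivated by the 5-bromo group and the side chain has no N–H to cyclise onto the indole.

Step 3
Reactants: 4 2-[2-(2,5-dibromo-1H-indol-3-yl)ethyl]isoindoline-1,3-dione
Product: 5 2-{2-[2,5-dibromo-1-(4-methylbenzenesulfonyl)-1H-indol-3-yl]ethyl}isoindoline-1,3-dione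
Conditions: NaH (1.2 equiv), TsCl (1.2 equiv), THF/DMF (4:1), 0 °C to rt
Reagents that add atoms: 4-methylbenzenesulfonyl chloride (Cc1ccc(cc1)S(Cl)(=O)=O)
Why: N-sulfonylation of the indolide anion; the tosyl group makes the indole electron-poor for the nitrene step and blocks ionisation at the future benzylic stereocentre.

Step 4
Reactants: 5 2-{2-[2,5-dibromo-1-(4-methylbenzenesulfonyl)-1H-indol-3-yl]ethyl}isoindoline-1,3-dione
Product: 6 2-[2,5-dibromo-1-(4-methylbenzenesulfonyl)-1H-indol-3-yl]ethan-1-amine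
Conditions: N2H4·H2O (4 equiv), EtOH/THF, 50 °C
Reagents that add atoms: none
Why: Ing–Manske hydrazinolysis of the phthalimide frees the primary amine; N-sulfonyl indoles and aryl bromides are inert to hydrazine at this temperature.

Step 5
Reactants: 7 2,2,2-trichloroethyl sulfamate
Product: 9 dimethyl N-(2,2,2-trichloroethoxysulfonyl)carbonimidodithioate, via disodium dithioimidocarbonate 8 (not isolated)
Conditions: NaH (2.1 equiv), CS2 (1.2 equiv), DMF, 0 °C; then MeI (2.2 equiv), 0 °C to rt
Reagents that add atoms: carbon disulfide (S=C=S); iodomethane (CI)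
Why: Dithiocarboxylation of the sulfamate anion followed by double S-methylation (SN2) is the standard route to N-sulfonyl dithioimidocarbonates.

Step 6
Reactants: 9 dimethyl N-(2,2,2-trichloroethoxysulfonyl)carbonimidodithioate
Product: 10 methyl N'-(2,2,2-trichloroethoxysulfonyl)carbamimidothioate
Conditions: NH3 (7 M in MeOH, 2 equiv), THF, 0 °C to rt
Reagents that add atoms: ammonia (N)
Why: Addition–elimination at the sulfonyl-activated imidocarbonate carbon stops after one MeS is replaced, because the resulting amino-isothiourea is much less electrophilic.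

Step 7
Reactants: 6 2-[2,5-dibromo-1-(4-methylbenzenesulfonyl)-1H-indol-3-yl]ethan-1-amine; 10 methyl N'-(2,2,2-trichloroethoxysulfonyl)carbamimidothioate
Product: 11 2,2,2-trichloroethyl N-[amino({2-[2,5-dibromo-1-(4-methylbenzenesulfonyl)-1H-indol-3-yl]ethyl}amino)methylidene]sulfamate
Conditions: 10 (1.1 equiv), Et3N (1 equiv), MeCN, 75 °C
Reagents that add atoms: none
Why: Guanidinylation of a primary amine by addition–elimination on an N-sulfonyl S-methylisothiourea, driven by loss of volatile methanethiol.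

Step 8
Reactants: 11 2,2,2-trichloroethyl N-[amino({2-[2,5-dibromo-1-(4-methylbenzenesulfonyl)-1H-indol-3-yl]ethyl}amino)methylidene]sulfamate
Product: 13 2,2,2-trichloroethyl N-{(4R)-4-[2,5-dibromo-1-(4-methylbenzenesulfonyl)-1H-indol-3-yl]imidazolidin-2-ylidene}sulfamate, via iminoiodinane 12 (not isolated)
Conditions: Rh2(S-tfpttl)4 [dirhodium tetrakis(N-tetrafluorophthaloyl-(S)-tert-leucinate)] (2 mol %), PhI(OAc)2 (1.6 equiv), MgO (2.5 equiv), PhCF3, 0 °C to rt
Reagents that add atoms: none
Why: Proposed new method: the NH2 end of the sulfonylguanidine condenses with PhI(OAc)2 to iminoiodinane 12, which transfers a guanidinyl nitrene to the dirhodium core; this electrophilic rhodium nitrene inserts, concertedly and with retention, into one of the two enantiotopic indol-3-ylmethylene C–H bonds through a five-membered ring-closing transition state, and the chiral bowl of four electron-poor N-tetrafluorophthaloyl tert-leucinate ligands is expected to distinguish the pro-R from the pro-S hydrogen and so set C4, while N-Ts and C2-Br suppress nitrene attack on the indole C2=C3 bond; the closest known reactions are the racemic Rh2(esp)2-catalysed oxidative cyclisation of Tces-guanidines to 2-aminoimidazolines and the enantioselective benzylic C–H amination of sulfamates with chiral dirhodium carboxylates, an asymmetric version on guanidine nitrene precursors not having been shown.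

Step 9
Reactants: 13 2,2,2-trichloroethyl N-{(4R)-4-[2,5-dibromo-1-(4-methylbenzenesulfonyl)-1H-indol-3-yl]imidazolidin-2-ylidene}sulfamate
Product: 15 (4R)-4-[2,5-dibromo-1-(4-methylbenzenesulfonyl)-1H-indol-3-yl]-4,5-dihydro-1H-imidazol-2-amine, via N-sulfonic acid 14 (not isolated)
Conditions: Zn dust, AcOH/MeOH (1:1), rt; filter; then 2 M aq. HCl/MeOH, 40 °C; aq. Na2CO3 work-up
Reagents that add atoms: none
Why: Reductive β-elimination of the trichloroethyl ester by Zn gives the guanidine N-sulfonic acid, whose N–S bond is then hydrolysed by acid; the N-tosyl group keeps the 2-bromoindole inert to acid and the stereocentre is not involved.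

Step 10
Reactants: 15 (4R)-4-[2,5-dibromo-1-(4-methylbenzenesulfonyl)-1H-indol-3-yl]-4,5-dihydro-1H-imidazol-2-amine
Product: 16 (4R)-4-(2,5-dibromo-1H-indol-3-yl)-4,5-dihydro-1H-imidazol-2-amine
Conditions: LiOH·H2O (5 equiv), THF/H2O (3:1), 50 °C
Reagents that add atoms: none
Why: Nucleophilic cleavage of the N-sulfonyl indole by hydroxide at sulfur, helped by the good 2,5-dibromoindolide leaving group; an alcohol-free medium gives only tosylate and no alkyl tosylate that could alkylate the guanidine.

**Compound list**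
1 | 5-bromotryptamine, 2-(5-bromo-1H-indol-3-yl)ethan-1-amine | NCCc1c[nH]c2ccc(Br)cc12 | starting material
2 | 2-{[2-(5-bromo-1H-indol-3-yl)ethyl]carbamoyl}benzoic acid (phthalamic acid) | OC(=O)c1ccccc1C(=O)NCCc1c[nH]c2ccc(Br)cc12 | intermediate
3 | 2-[2-(5-bromo-1H-indol-3-yl)ethyl]isoindoline-1,3-dione | O=C1c2ccccc2C(=O)N1CCc1c[nH]c2ccc(Br)cc12 | intermediate
4 | 2-[2-(2,5-dibromo-1H-indol-3-yl)ethyl]isoindoline-1,3-dione | O=C1c2ccccc2C(=O)N1CCc1c(Br)[nH]c2ccc(Br)cc12 | intermediate
5 | 2-{2-[2,5-dibromo-1-(4-methylbenzenesulfonyl)-1H-indol-3-yl]ethyl}isoindoline-1,3-dione | O=C1c2ccccc2C(=O)N1CCc1c(Br)n(S(=O)(=O)c2ccc(C)cc2)c2ccc(Br)cc12 | intermediate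
6 | 2-[2,5-dibromo-1-(4-methylbenzenesulfonyl)-1H-indol-3-yl]ethan-1-amine | NCCc1c(Br)n(S(=O)(=O)c2ccc(C)cc2)c2ccc(Br)cc12 | intermediate
7 | 2,2,2-trichloroethyl sulfamate | NS(=O)(=O)OCC(Cl)(Cl)Cl | starting material
8 | disodium N-(2,2,2-trichloroethoxysulfonyl)carbonimidodithioate | [Na+].[Na+].[S-]C([S-])=NS(=O)(=O)OCC(Cl)(Cl)Cl | intermediate
9 | dimethyl N-(2,2,2-trichloroethoxysulfonyl)carbonimidodithioate | CSC(SC)=NS(=O)(=O)OCC(Cl)(Cl)Cl | intermediate
10 | methyl N'-(2,2,2-trichloroethoxysulfonyl)carbamimidothioate | CSC(N)=NS(=O)(=O)OCC(Cl)(Cl)Cl | intermediate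
11 | 2,2,2-trichloroethyl N-[amino({2-[2,5-dibromo-1-(4-methylbenzenesulfonyl)-1H-indol-3-yl]ethyl}amino)methylidene]sulfamate | NC(NCCc1c(Br)n(S(=O)(=O)c2ccc(C)cc2)c2ccc(Br)cc12)=NS(=O)(=O)OCC(Cl)(Cl)Cl | intermediate
12 | iminoiodinane of 11: 2,2,2-trichloroethyl N-[({2-[2,5-dibromo-1-(4-methylbenzenesulfonyl)-1H-indol-3-yl]ethyl}amino)(phenyl-λ3-iodanylideneamino)methylidene]sulfamate | O=S(=O)(OCC(Cl)(Cl)Cl)N=C(NCCc1c(Br)n(S(=O)(=O)c2ccc(C)cc2)c2ccc(Br)cc12)N=Ic1ccccc1 | intermediate
13 | 2,2,2-trichloroethyl N-{(4R)-4-[2,5-dibromo-1-(4-methylbenzenesulfonyl)-1H-indol-3-yl]imidazolidin-2-ylidene}sulfamate | ClC(Cl)(Cl)COS(=O)(=O)N=C1N[C@H](c2c(Br)n(S(=O)(=O)c3ccc(C)cc3)c3ccc(Br)cc23)CN1 | intermediate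
14 | N-{(4R)-4-[2,5-dibromo-1-(4-methylbenzenesulfonyl)-1H-indol-3-yl]imidazolidin-2-ylidene}sulfamic acid | OS(=O)(=O)N=C1N[C@H](c2c(Br)n(S(=O)(=O)c3ccc(C)cc3)c3ccc(Br)cc23)CN1 | intermediate
15 | (4R)-4-[2,5-dibromo-1-(4-methylbenzenesulfonyl)-1H-indol-3-yl]-4,5-dihydro-1H-imidazol-2-amine | NC1=N[C@H](c2c(Br)n(S(=O)(=O)c3ccc(C)cc3)c3ccc(Br)cc23)CN1 | intermediate
16 | (4R)-4-(2,5-dibromo-1H-indol-3-yl)-4,5-dihydro-1H-imidazol-2-amine (CNP0165428.1) | NC1=N[C@H](c2c(Br)[nH]c3ccc(Br)cc23)CN1 | target

**Summary**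
Total step count: 10. Longest linear sequence: 8 steps (steps 1–4 and 7–10, from 1); steps 5 and 6 form a two-step branch that joins at step 7.

**Steps most likely to fail**

Step 8 (the proposed new step) may give low enantioselectivity or poor turnover with the chiral catalyst. The fallback uses known chemistry and takes the stereochemistry from resolution instead of catalyst control. It sets out from 11, which is cyclised with achiral Rh2(esp)2 [dirhodium bis(α,α,α',α'-tetramethyl-1,3-benzenedipropanoate)], PhI(OAc)2 and MgO in toluene at 40 °C, the established racemic cyclisation of Tces-guanidines. This gives racemic 2,2,2-trichloroethyl N-{4-[2,5-dibromo-1-(4-methylbenzenesulfonyl)-1H-indol-3-yl]imidazolidin-2-ylidene}sulfamate F1. F1 is resolved by preparative supercritical-fluid chromatography on an amylose tris(3,5-dimethylphenylcarbamate) phase. The route is rejoined at 13, and the unwanted 2,2,2-trichloroethyl N-{(4S)-4-[2,5-dibromo-1-(4-methylbenzenesulfonyl)-1H-indol-3-yl]imidazolidin-2-ylidene}sulfamate F2 is set aside.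

Step 7 may be sluggish, because amino-isothiourea 10 is a weak electrophile and long heating may damage the trichloroethyl ester. The fallback reverses the order of the two C–N bond formations so that the valuable amine does the easy displacement. It sets out from 6 and 9, which react in CH2Cl2 at rt to give methyl N-{2-[2,5-dibromo-1-(4-methylbenzenesulfonyl)-1H-indol-3-yl]ethyl}-N'-(2,2,2-trichloroethoxysulfonyl)carbamimidothioate F3. A large excess of NH3 (0.5 M in 1,4-dioxane, sealed tube, 60 °C) then replaces the second methylthio group, and the route is rejoined at 11.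

Step 10 exposes the free cyclic guanidine to hot hydroxide, which may hydrolyse it to the cyclic urea, or the detosylation may be slow. The fallback changes the order of deprotection so that the tosyl group leaves while the guanidine is still masked as the non-basic sulfonylguanidine. It sets out from 13, which is treated with Bu4NF in THF at 50 °C to give 2,2,2-trichloroethyl N-[(4R)-4-(2,5-dibromo-1H-indol-3-yl)imidazolidin-2-ylidene]sulfamate F4. Zn dust in AcOH/MeOH then gives N-[(4R)-4-(2,5-dibromo-1H-indol-3-yl)imidazolidin-2-ylidene]sulfamic acid F5, which is hydrolysed in the same flask with 2 M aq. HCl/MeOH at rt, and the route is rejoined at 16.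

**Further compounds**
F1 | step 8 | racemic 2,2,2-trichloroethyl N-{4-[2,5-dibromo-1-(4-methylbenzenesulfonyl)-1H-indol-3-yl]imidazolidin-2-ylidene}sulfamate | ClC(Cl)(Cl)COS(=O)(=O)N=C1NC(c2c(Br)n(S(=O)(=O)c3ccc(C)cc3)c3ccc(Br)cc23)CN1
F2 | step 8 | 2,2,2-trichloroethyl N-{(4S)-4-[2,5-dibromo-1-(4-methylbenzenesulfonyl)-1H-indol-3-yl]imidazolidin-2-ylidene}sulfamate | ClC(Cl)(Cl)COS(=O)(=O)N=C1N[C@@H](c2c(Br)n(S(=O)(=O)c3ccc(C)cc3)c3ccc(Br)cc23)CN1
F3 | step 7 | methyl N-{2-[2,5-dibromo-1-(4-methylbenzenesulfonyl)-1H-indol-3-yl]ethyl}-N'-(2,2,2-trichloroethoxysulfonyl)carbamimidothioate | CSC(NCCc1c(Br)n(S(=O)(=O)c2ccc(C)cc2)c2ccc(Br)cc12)=NS(=O)(=O)OCC(Cl)(Cl)Cl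
F4 | step 10 | 2,2,2-trichloroethyl N-[(4R)-4-(2,5-dibromo-1H-indol-3-yl)imidazolidin-2-ylidene]sulfamate | ClC(Cl)(Cl)COS(=O)(=O)N=C1N[C@H](c2c(Br)[nH]c3ccc(Br)cc23)CN1
F5 | step 10 | N-[(4R)-4-(2,5-dibromo-1H-indol-3-yl)imidazolidin-2-ylidene]sulfamic acid | OS(=O)(=O)N=C1N[C@H](c2c(Br)[nH]c3ccc(Br)cc23)CN1
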